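Late in the birch run the target turns over, from 0.0788 M at 2.1 h to 0.0698 M at 4.0 h, and that turn stands against your hunch that the cedar run simply gives the elm target times the catalyst ratio, which would be 116% of the substrate charge, more than the charge holds.

| flask | substrate | coupling partner | catalyst | time |
|---|---|---|---|---|
| elm | 0.300 M | 0.450 M | 0.00150 M |  |
| maple | 0.150 M | 0.300 M | 0.00150 M |  |
| birch | 0.300 M | 0.900 M | 0.00150 M |  |
| ash | 0.900 M | 0.450 M | 0.00150 M |  |
| cedar | 0.300 M | 0.450 M | 0.00750 M | 4.0 h |

| run | time / h | [target] / M |
|---|---|---|
| elm run | 0.16 | 0.0074 |
| elm run | 0.30 | 0.0137 |
| elm run | 0.58 | 0.0233 |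
| elm run | 1.1 | 0.0387 |
| elm run | 2.1 | 0.0594 |
| elm run | 4.0 | 0.0694 |
| maple run | 0.16 | 0.0021 |
| maple run | 0.30 | 0.0038 |
| maple run | 0.58 | 0.0112 |
| maple run | 1.1 | 0.0177 |
| maple run | 2.1 | 0.0276 |
| maple run | 4.0 | 0.0365 |
| birch run | 0.16 | 0.0149 |
| birch run | 0.30 | 0.0261 |
| birch run | 0.58 | 0.0427 |
| birch run | 1.1 | 0.0640 |
| birch run | 2.1 | 0.0788 |
| birch run | 4.0 | 0.0698 |
| ash run | 0.16 | 0.0125 |
| ash run | 0.30 | 0.0226 |
| ash run | 0.58 | 0.0393 |
| ash run | 1.1 | 0.0656 |
| ash run | 2.1 | 0.0940 |
| ash run | 4.0 | 0.1152 |

(standard deviation of a reading: 9 × 10⁻⁴ M)

- how the opening rate goes with [substrate] round the charge of the elm run: the exponent of the rate at two percent of substrate gone to target (one fixed amount of target, the same in the runs compared)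
- how the opening rate goes with [coupling partner] round the charge of the elm run: the exponent of the rate at two percent of substrate gone to target
- target in the cedar run at 4.0 h, as a share of the substrate charged

- Overall: substrate + coupling partner -> target, with catalyst as catalyst.
- Constant volume, constant temperature.
- The analysis sees a species whether free or bound.
- "The second partner" is coupling partner.
- An order is taken over about fifteen percent of the charge, up and down.

With twice the coupling partner, the birch run reads 2.01 times the elm target at 0.16 h, and with 3.00 times the substrate the ash run reads 1.69 times that target, so making looks first order in partner and below first order in substrate.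

This reckoning assumes, untested by the runs, that loss of target is first order in target and in partner, and that catalyst speeds making but not loss. Partner then cancels from the ratio of the two rates. The highest birch reading is 26.3% of the charge, and this reckoning takes that share as the ceiling c, the target share at which loss just equals making, which is the field's selectivity factor, making over loss at target equal to the charge. That reading stands at 2.1 h, with at most 0.221 M of substrate left, yet c is held constant here as a simplification, so it is a rough figure. With p the target and x the substrate turned to target, both as fractions of the charge:

dp/dx = 1 − p/c, so p = c·(1 − e^(−x/c))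

The catalyst ratio lifts the ceiling for the cedar run to c = 131%. Substrate there has a time constant set by the scaled elm opening rate, read as the elm target at 0.30 h over that time, and stretched by the ratio of partner at the charge to partner halfway through:

τ = 1.97 h, x = 1 − e^(−t/τ) = 86.9% at 4.0 h

p = 63.5%

The forecast gives 0.63, 1 and 45%, lower than this reckoning, and it warns that “catalyst response and the catalyst dependence of the loss step are both untested”.

The cedar run gives 55.9% of its charge at 4.0 h, 7.6 percentage points under this reckoning, with orders 0.66 in substrate and 1.0 in partner.

    catalyst + substrate ⇌ catalyst-substrate complex, settled at all times (2.070 /M)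
    catalyst-substrate complex + coupling partner → target + catalyst + by-product (189.4 /M/h)
    2 substrate → homo dimer (0.2351 /M/h)
    target + coupling partner → side product (0.6624 /M/h)

Making and loss each take one coupling partner in these steps. The cedar target stands at 42.7% of its reckoned c and at twice the birch reading of c. The elm run, with the substrate and catalyst of the birch run and half its partner, read 23.1% at 4.0 h, below that same birch reading of 26.3%.

The readings stem from a simulated flask from invented constants, and the scatter is random.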